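**Plan**

1. Retrosynthesis: the side-chain ester C–O bond is cut first (shikonin plus 3-hydroxy-3-methylbutanoic acid). Next comes the quinone-ring bond between carbonyl carbon C1 and the side-chain-bearing carbon C2, then the C3–C4 bond (acetylide plus dione carbonyl). Last are the two bonds that tie a two-carbon ketene equivalent to a symmetric aryne.
2. Enabling feature: the quinone ring C1(=O)–C2(R)=C3(H)–C4(=O), fused at C4a/C8a to a benzene ring with like oxygens at C5 and C8, is an isomer of a 2-alkynyl-2-hydroxybenzocyclobutenone (C1 = ring ketone, C2≡C3 = alkyne, C4–OH = carbinol, its hydrogen ending on C3). The mirror symmetry of the 3,6-dioxygenated benzocyclobutenedione makes its two carbonyl groups equivalent.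
3. Forward, fragment A: an aryne (2+2) cycloaddition with a ketene acetal puts a temporary four-membered ring on the dioxygenated benzene; oxidation gives the 1,2-dione; the methyl ethers are exchanged for silyl ethers.
4. Forward, fragment B: Weinreb ynone, asymmetric transfer hydrogenation, O-silylation, C-desilylation. Its lithium acetylide adds to the dione, and thermal ring expansion (Moore cyclization) closes the quinone ring and consumes the four-membered ring.
5. One fluoride step removes all three silyl groups to give shikonin; Steglich esterification gives the target.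
6. Stereochemistry: the single (R)-centre is set by Noyori transfer hydrogenation of the ynone and is carried through unchanged as a spectator.

Key step: step 11

Remark: naphthazarin tautomers interconvert rapidly and are one compound; all such compounds are written as the tautomer of the given SMILES (side chain on the quinone ring).

**Route**

Step 1
Reactants: 1 2-bromo-1,4-dimethoxybenzene; 2 1,1-diethoxyethene
Product: 5 2,5-dimethoxybicyclo[4.2.0]octa-1,3,5-trien-7-one (3,6-dimethoxybenzocyclobutenone), via 3,6-dimethoxybenzyne 3 (not isolated), via diethyl ketal 4 (not isolated)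
Conditions: NaNH2 (2 equiv), 2 (excess), THF, reflux; then aq. HCl (1 mol/L), THF, rt
Reagents that add atoms: water, O
Why: Elimination of HBr with NaNH2 gives the symmetric aryne 3, flanked on both sides by methoxy-bearing carbons so that only one orientation exists, which should undergo the known aryne–ketene acetal (2+2) cycloaddition to 4, and mild acid hydrolysis of the ketal gives 5.

Step 2
Reactants: 5 2,5-dimethoxybicyclo[4.2.0]octa-1,3,5-trien-7-one
Product: 7 2,5-dimethoxybicyclo[4.2.0]octa-1,3,5-triene-7,8-dione (3,6-dimethoxybenzocyclobutene-1,2-dione), via gem-dibromide 6 (not isolated)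
Conditions: N-bromosuccinimide (2.2 equiv), dibenzoyl peroxide (cat.), CCl4, reflux; then 50% aq. H2SO4, 60 °C
Reagents that add atoms: water, O
Why: Wohl–Ziegler radical bromination should occur twice at the only sp3 C–H position, which is benzylic and alpha to the ketone, and acid hydrolysis of the gem-dibromide gives the 1,2-dione, the standard entry to benzocyclobutenediones.

Step 3
Reactants: 7 2,5-dimethoxybicyclo[4.2.0]octa-1,3,5-triene-7,8-dione
Product: 8 2,5-dihydroxybicyclo[4.2.0]octa-1,3,5-triene-7,8-dione
Conditions: BBr3 (3 equiv), CH2Cl2, −78 °C → rt; then H2O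
Reagents that add atoms: none
Why: Lewis acid ether cleavage, in which bromide attacks the boron-activated methyl groups in an SN2 step, should free both phenols, while the dione has no enolisable hydrogen and is inert to the reagent.

Step 4
Reactants: 8 2,5-dihydroxybicyclo[4.2.0]octa-1,3,5-triene-7,8-dione
Product: 9 2,5-bis(tert-butyldimethylsilyloxy)bicyclo[4.2.0]octa-1,3,5-triene-7,8-dione
Conditions: TBSOTf (2.4 equiv), 2,6-lutidine, CH2Cl2, −20 → 0 °C
Reagents that add atoms: tert-butyldimethylsilyl trifluoromethanesulfonate, CC(C)(C)[Si](C)(C)OS(=O)(=O)C(F)(F)F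
Why: Phenol silylation with a silyl triflate and a hindered, non-nucleophilic base avoids nucleophilic opening of the strained dione and installs groups that tolerate the organolithium and thermal steps and leave with fluoride.

Step 5
Reactants: 10 4-methylpent-3-enoic acid
Product: 12 N-methoxy-N,4-dimethylpent-3-enamide, via acyl imidazolide 11 (not isolated)
Conditions: 1,1'-carbonyldiimidazole, CH2Cl2, rt; then MeNHOMe·HCl, rt
Reagents that add atoms: N,O-dimethylhydroxylamine hydrochloride, CNOC.Cl
Why: Amide formation through the acyl imidazolide runs without added strong base, so the beta,gamma double bond should stay out of conjugation, and gives the Weinreb amide.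

Step 6
Reactants: 12 N-methoxy-N,4-dimethylpent-3-enamide; 13 ethynyltrimethylsilane
Product: 15 6-methyl-1-(trimethylsilyl)hept-5-en-1-yn-3-one, via lithium trimethylsilylacetylide 14 (not isolated)
Conditions: 13, n-BuLi, THF, −78 °C; then 12, −78 → −20 °C; cold aq. HCl (1 mol/L) quench
Reagents that add atoms: none
Why: Weinreb ketone synthesis, in which the chelated tetrahedral adduct stops at the ketone stage and is released only on cold acidic quench, which also ties up the liberated amine so that it cannot add to the ynone.

Step 7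
Reactants: 15 6-methyl-1-(trimethylsilyl)hept-5-en-1-yn-3-one
Product: 16 (3R)-6-methyl-1-(trimethylsilyl)hept-5-en-1-yn-3-ol
Conditions: Ru[(R,R)-TsDPEN](p-cymene) (preformed amido complex, 1 mol%, no added base), i-PrOH, rt
Reagents that add atoms: none
Why: Noyori asymmetric transfer hydrogenation of an alkynyl ketone, in which the (R,R)-catalyst should give the (R)-propargylic alcohol by analogy with simple alkynyl alkyl ketones (the alkyne plays the part of the aryl group of an aryl ketone), the base-free catalyst avoiding isomerisation of the skipped enone; this sets the only stereocentre of the target.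

Step 8
Reactants: 16 (3R)-6-methyl-1-(trimethylsilyl)hept-5-en-1-yn-3-ol
Product: 17 (3R)-3-(tert-butyldimethylsilyloxy)-6-methyl-1-(trimethylsilyl)hept-5-en-1-yne
Conditions: TBSCl, imidazole, DMF, rt
Reagents that add atoms: tert-butyldimethylsilyl chloride, CC(C)(C)[Si](C)(C)Cl
Why: Standard imidazole-promoted silyl ether formation protects the carbinol for the organolithium step without touching the stereocentre.

Step 9
Reactants: 17 (3R)-3-(tert-butyldimethylsilyloxy)-6-methyl-1-(trimethylsilyl)hept-5-en-1-yne
Product: 18 (3R)-3-(tert-butyldimethylsilyloxy)-6-methylhept-5-en-1-yne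
Conditions: K2CO3 (0.2 equiv), MeOH, 0 °C → rt
Reagents that add atoms: none
Why: Protodesilylation of a silylalkyne by methanolysis under catalytic carbonate is selective for the C–Si bond over the hindered secondary silyl ether.

Step 10
Reactants: 18 (3R)-3-(tert-butyldimethylsilyloxy)-6-methylhept-5-en-1-yne; 9 2,5-bis(tert-butyldimethylsilyloxy)bicyclo[4.2.0]octa-1,3,5-triene-7,8-dione
Product: 20 8-hydroxy-8-[(3R)-3-(tert-butyldimethylsilyloxy)-6-methylhept-5-en-1-yn-1-yl]-2,5-bis(tert-butyldimethylsilyloxy)bicyclo[4.2.0]octa-1,3,5-trien-7-one (both C8 epimers), via lithium acetylide 19 (not isolated)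
Conditions: 18, n-BuLi (1.0 equiv), THF, −78 °C; cannulated into 9 (1.1 equiv), THF, −78 °C; AcOH quench at −78 °C
Reagents that add atoms: none
Why: 1,2-Addition of a lithium acetylide to a benzocyclobutenedione, in which the two carbonyl groups of 9 are equivalent by symmetry so that one constitution results, the alkoxide formed deactivates the second carbonyl, and the new carbinol centre is destroyed in the next step.

Step 11
Reactants: 20 8-hydroxy-8-[(3R)-3-(tert-butyldimethylsilyloxy)-6-methylhept-5-en-1-yn-1-yl]-2,5-bis(tert-butyldimethylsilyloxy)bicyclo[4.2.0]octa-1,3,5-trien-7-one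
Product: 23 2-[(1R)-1-(tert-butyldimethylsilyloxy)-4-methylpent-3-en-1-yl]-5,8-bis(tert-butyldimethylsilyloxy)naphthalene-1,4-dione, via enynyl ketene 21 (not isolated), via diradical 22 (not isolated)
Conditions: mesitylene (degassed, 0.01 mol/L), 150 °C, argon
Reagents that add atoms: none
Why: Moore cyclization, the thermal ring expansion of a 4-alkynyl-4-hydroxycyclobutenone to a quinone, a reaction type known for 2-alkynyl-2-hydroxybenzocyclobutenones: conrotatory 4π electrocyclic opening of the four-membered ring of 20 breaks the C7–C8 bond and gives the o-quinoid enynyl ketene 21, the hydroxyl turning outward (torquoselectivity of a donor) so that the alkyne comes to lie beside the ketene. The ketene carbon then bonds to the distal alkyne carbon, the one that carries the stereogenic side chain, which closes the six-membered ring in a 6-endo-dig mode, restores the benzene ring and leaves the σ,π-diradical 22 (naphthoxyl oxygen radical, σ-radical on the former proximal alkyne carbon). Transfer of the hydroxyl hydrogen to the σ-radical carbon gives quinone 23, so the carbinol carbon becomes the second carbonyl and its hydrogen the lone quinone C–H. No stereocentre is formed: the two C8 epimers of 20 converge, and the (R)-centre is a spectator that is not acidic under neutral thermal conditions and not conjugated with the σ-radical. The step needs six- over five-membered closure (the latter would lead to a 2-alkylideneindane-1,3-dione) and hydrogen delivery from O–H and not from the allylic CH2 of the side chain; the alkyne terminus carries an sp3 carbon and no radical-stabilising group, which favours the six-membered mode, the free hydroxyl sits next to the radical carbon, and high dilution in a non-donor solvent suppresses intermolecular paths. Orientation is not an issue, since the alkyne is fixed to the carbinol carbon and 9 has two equivalent carbonyl groups.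

Step 12
Reactants: 23 2-[(1R)-1-(tert-butyldimethylsilyloxy)-4-methylpent-3-en-1-yl]-5,8-bis(tert-butyldimethylsilyloxy)naphthalene-1,4-dione
Product: 24 shikonin, 5,8-dihydroxy-2-[(1R)-1-hydroxy-4-methylpent-3-en-1-yl]naphthalene-1,4-dione
Conditions: HF·pyridine (excess), pyridine, THF, 0 °C → rt
Reagents that add atoms: none
Why: Global desilylation with buffered fluoride should cleave the two aryl and the one secondary alkyl silyl ether under non-oxidising, only weakly acidic conditions that leave the trisubstituted alkene, the quinone and the stereocentre untouched.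

Step 13
Reactants: 24 shikonin; 25 3-hydroxy-3-methylbutanoic acid
Product: 26 beta-HIVS, (1R)-1-(5,8-dihydroxy-1,4-dioxo-1,4-dihydronaphthalen-2-yl)-4-methylpent-3-en-1-yl 3-hydroxy-3-methylbutanoate
Conditions: N,N'-dicyclohexylcarbodiimide, DMAP (cat.), CH2Cl2, 0 °C → rt
Reagents that add atoms: none
Why: Steglich esterification, in which the secondary side-chain hydroxyl should be acylated in preference to the two phenols (held in strong hydrogen bonds to the quinone carbonyls) and to the hindered tertiary hydroxyl of 25, with retention at C1' because no bond to the stereocentre is made or broken.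

**Compound list**

1 | 2-bromo-1,4-dimethoxybenzene | COc1ccc(OC)c(Br)c1 | starting material
2 | 1,1-diethoxyethene | C=C(OCC)OCC | starting material
3 | 3,6-dimethoxybenzyne | COC1=CC=C(OC)C#C1 | intermediate (not isolated)
4 | 7,7-diethoxy-2,5-dimethoxybicyclo[4.2.0]octa-1,3,5-triene | CCOC1(OCC)Cc2c(OC)ccc(OC)c21 | intermediate (not isolated)
5 | 2,5-dimethoxybicyclo[4.2.0]octa-1,3,5-trien-7-one | COc1ccc(OC)c2c1CC2=O | intermediate
6 | 8,8-dibromo-2,5-dimethoxybicyclo[4.2.0]octa-1,3,5-trien-7-one | COc1ccc(OC)c2c1C(Br)(Br)C2=O | intermediate (not isolated)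
7 | 2,5-dimethoxybicyclo[4.2.0]octa-1,3,5-triene-7,8-dione | COc1ccc(OC)c2c1C(=O)C2=O | intermediate
8 | 2,5-dihydroxybicyclo[4.2.0]octa-1,3,5-triene-7,8-dione | Oc1ccc(O)c2c1C(=O)C2=O | intermediate
9 | 2,5-bis(tert-butyldimethylsilyloxy)bicyclo[4.2.0]octa-1,3,5-triene-7,8-dione | CC(C)(C)[Si](C)(C)Oc1ccc(O[Si](C)(C)C(C)(C)C)c2c1C(=O)C2=O | intermediate
10 | 4-methylpent-3-enoic acid | CC(C)=CCC(=O)O | starting material
11 | 1-(4-methylpent-3-enoyl)imidazole | CC(C)=CCC(=O)n1ccnc1 | intermediate (not isolated)
12 | N-methoxy-N,4-dimethylpent-3-enamide | CC(C)=CCC(=O)N(C)OC | intermediate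
13 | ethynyltrimethylsilane | C#C[Si](C)(C)C | starting material
14 | lithium (trimethylsilyl)acetylide | [Li]C#C[Si](C)(C)C | intermediate (not isolated)
15 | 6-methyl-1-(trimethylsilyl)hept-5-en-1-yn-3-one | CC(C)=CCC(=O)C#C[Si](C)(C)C | intermediate
16 | (3R)-6-methyl-1-(trimethylsilyl)hept-5-en-1-yn-3-ol | CC(C)=CC[C@@H](O)C#C[Si](C)(C)C | intermediate
17 | (3R)-3-(tert-butyldimethylsilyloxy)-6-methyl-1-(trimethylsilyl)hept-5-en-1-yne | CC(C)=CC[C@@H](O[Si](C)(C)C(C)(C)C)C#C[Si](C)(C)C | intermediate
18 | (3R)-3-(tert-butyldimethylsilyloxy)-6-methylhept-5-en-1-yne | CC(C)=CC[C@@H](O[Si](C)(C)C(C)(C)C)C#C | intermediate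
19 | lithium acetylide of 18 | CC(C)=CC[C@@H](O[Si](C)(C)C(C)(C)C)C#C[Li] | intermediate (not isolated)
20 | 8-hydroxy-8-[(3R)-3-(tert-butyldimethylsilyloxy)-6-methylhept-5-en-1-yn-1-yl]-2,5-bis(tert-butyldimethylsilyloxy)bicyclo[4.2.0]octa-1,3,5-trien-7-one (both C8 epimers) | CC(C)=CC[C@@H](O[Si](C)(C)C(C)(C)C)C#CC1(O)C(=O)c2c(O[Si](C)(C)C(C)(C)C)ccc(O[Si](C)(C)C(C)(C)C)c21 | intermediate
21 | o-quinoid enynyl ketene from ring opening of 20 | CC(C)=CC[C@@H](O[Si](C)(C)C(C)(C)C)C#CC(O)=C1C(O[Si](C)(C)C(C)(C)C)=CC=C(O[Si](C)(C)C(C)(C)C)C1=C=O | intermediate (not isolated)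
22 | 4-hydroxy-1-naphthoxyl-3-yl diradical from closure of 21 | CC(C)=CC[C@@H](O[Si](C)(C)C(C)(C)C)C1=[C]C(O)=C2C(O[Si](C)(C)C(C)(C)C)=CC=C(O[Si](C)(C)C(C)(C)C)C2=C1[O] | intermediate (not isolated)
23 | 2-[(1R)-1-(tert-butyldimethylsilyloxy)-4-methylpent-3-en-1-yl]-5,8-bis(tert-butyldimethylsilyloxy)naphthalene-1,4-dione | CC(C)=CC[C@@H](O[Si](C)(C)C(C)(C)C)C1=CC(=O)c2c(O[Si](C)(C)C(C)(C)C)ccc(O[Si](C)(C)C(C)(C)C)c2C1=O | intermediate
24 | shikonin, 5,8-dihydroxy-2-[(1R)-1-hydroxy-4-methylpent-3-en-1-yl]naphthalene-1,4-dione | CC(C)=CC[C@@H](O)C1=CC(=O)c2c(O)ccc(O)c2C1=O | intermediate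
25 | 3-hydroxy-3-methylbutanoic acid | CC(C)(O)CC(=O)O | starting material
26 | beta-HIVS, (1R)-1-(5,8-dihydroxy-1,4-dioxo-1,4-dihydronaphthalen-2-yl)-4-methylpent-3-en-1-yl 3-hydroxy-3-methylbutanoate | CC(C)=CC[C@@H](OC(=O)CC(C)(C)O)C1=CC(=O)c2c(O)ccc(O)c2C1=O | target

**Step count**

Total steps: 13. Longest linear sequence: 9 steps (steps 5 to 13, from 10).

**Steps most likely to fail**

Step 11. The ketene may close onto the proximal alkyne carbon (five-membered mode), or the aryl σ-radical may abstract an allylic hydrogen of the side chain instead of receiving the hydroxyl hydrogen. The fallback makes the same bond and ring by the phthaloylcobalt route and sets out from 9 and 18. Compound 9 and ClCo(PPh3)3 (monovalent cobalt) in chlorobenzene at 60 °C should give, by insertion of cobalt into the C7–C8 bond of the dione, chloro[3,6-bis(tert-butyldimethylsilyloxy)phthaloyl]bis(triphenylphosphine)cobalt F1. Chloride abstraction with AgBF4 in MeCN and heating with 18 at 80 °C should insert the alkyne into a cobalt–acyl bond and close the quinone ring by reductive elimination. Both insertion orientations give the same product, and the route is rejoined at 23.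

Step 10. An aryl silyl group may migrate to, or be cleaved by, the newly formed alkoxide, and a second acetylide may add. The fallback replaces the aryl silyl ethers by acetals that cannot migrate and sets out from 8. Chloromethyl methyl ether and i-Pr2NEt in CH2Cl2 should give 2,5-bis(methoxymethoxy)bicyclo[4.2.0]octa-1,3,5-triene-7,8-dione F2. Addition of 19 as in step 10 should give 8-hydroxy-8-[(3R)-3-(tert-butyldimethylsilyloxy)-6-methylhept-5-en-1-yn-1-yl]-2,5-bis(methoxymethoxy)bicyclo[4.2.0]octa-1,3,5-trien-7-one F3. Thermolysis as in step 11 should give 2-[(1R)-1-(tert-butyldimethylsilyloxy)-4-methylpent-3-en-1-yl]-5,8-bis(methoxymethoxy)naphthalene-1,4-dione F4. Aqueous HCl in THF at rt then removes both acetals and the silyl ether, and the route is rejoined at 24.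

Step 13. The activated acid may acylate its own tertiary hydroxyl (oligomer or beta-lactone formation), or a phenolic oxygen may be acylated in competition. The fallback masks the tertiary hydroxyl and sets out from 25. Et3SiCl and imidazole in DMF should give triethylsilyl 3-methyl-3-(triethylsilyloxy)butanoate F5. K2CO3 in aqueous MeOH cleaves only the silyl ester to give 3-methyl-3-(triethylsilyloxy)butanoic acid F6. Coupling of this acid with 24 under the conditions of step 13 should give (1R)-1-(5,8-dihydroxy-1,4-dioxo-1,4-dihydronaphthalen-2-yl)-4-methylpent-3-en-1-yl 3-methyl-3-(triethylsilyloxy)butanoate F7. HF·pyridine in THF removes the tertiary silyl ether, and the route is rejoined at 26.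

**Further compounds**

F1 | step 11 | chloro[3,6-bis(tert-butyldimethylsilyloxy)phthaloyl]bis(triphenylphosphine)cobalt | O=C1c2c(O[Si](C)(C)C(C)(C)C)ccc(O[Si](C)(C)C(C)(C)C)c2C(=O)[Co-2]1(Cl)([P+](c1ccccc1)(c1ccccc1)c1ccccc1)[P+](c1ccccc1)(c1ccccc1)c1ccccc1
F2 | step 10 | 2,5-bis(methoxymethoxy)bicyclo[4.2.0]octa-1,3,5-triene-7,8-dione | COCOc1ccc(OCOC)c2c1C(=O)C2=O
F3 | step 10 | 8-hydroxy-8-[(3R)-3-(tert-butyldimethylsilyloxy)-6-methylhept-5-en-1-yn-1-yl]-2,5-bis(methoxymethoxy)bicyclo[4.2.0]octa-1,3,5-trien-7-one | CC(C)=CC[C@@H](O[Si](C)(C)C(C)(C)C)C#CC1(O)C(=O)c2c(OCOC)ccc(OCOC)c21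
F4 | step 10 | 2-[(1R)-1-(tert-butyldimethylsilyloxy)-4-methylpent-3-en-1-yl]-5,8-bis(methoxymethoxy)naphthalene-1,4-dione | CC(C)=CC[C@@H](O[Si](C)(C)C(C)(C)C)C1=CC(=O)c2c(OCOC)ccc(OCOC)c2C1=O
F5 | step 13 | triethylsilyl 3-methyl-3-(triethylsilyloxy)butanoate | CC[Si](CC)(CC)OC(=O)CC(C)(C)O[Si](CC)(CC)CC
F6 | step 13 | 3-methyl-3-(triethylsilyloxy)butanoic acid | CC[Si](CC)(CC)OC(C)(C)CC(=O)O
F7 | step 13 | (1R)-1-(5,8-dihydroxy-1,4-dioxo-1,4-dihydronaphthalen-2-yl)-4-methylpent-3-en-1-yl 3-methyl-3-(triethylsilyloxy)butanoate | CC(C)=CC[C@@H](OC(=O)CC(C)(C)O[Si](CC)(CC)CC)C1=CC(=O)c2c(O)ccc(O)c2C1=O
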